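Each E made takes one Q and one L, so while nothing else takes either, the gap [L] − [Q] stays at its charged 0.200 M, and each reading of E becomes a pair of concentrations.

| flask | Q | L | E | time |
|---|---|---|---|---|
| west | 1.00 M | 1.20 M |  |  |
| north-west | 1.00 M | 1.20 M | 0.300 M |  |
| south-east | 1.00 M | 1.20 M |  | 78 min |

| run | time / min | [E] / M |
|---|---|---|
| west run | 6.2 | 0.146 |
| west run | 12 | 0.224 |
| west run | 19 | 0.293 |
| west run | 25 | 0.349 |
| west run | 31 | 0.397 |
| north-west run | 6.2 | 0.429 |
| north-west run | 12 | 0.520 |
| north-west run | 19 | 0.602 |
| north-west run | 25 | 0.654 |
| north-west run | 31 | 0.699 |

(scatter of a reading: 0.005 M)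

- E in the south-east run at 78 min, as a share of the Q charged

- Overall: Q + L -> E.
- Constant volume, constant temperature.
- The analysis sees a species whether free or bound.
- "The second partner" is L.

The charge of Q is smaller than that of L. If the rate were k[Q][L], ln([L]/[Q]) would climb straight in time, with slope k times the gap. In the west run between 19 min and 31 min this reads 0.0156 /M/min, give or take 0.00106 /M/min: this is our pace, the second-order constant that the balance implies over one stretch. The south-east flask has the west charge. Held from 31 min to 78 min, the pace gives 63.1%.

But is it a constant at all? Over the first 6.2 min of the west run it reads 0.0227 /M/min, higher than our figure. Between 6.2 min and 19 min it reads 0.0151 /M/min, inside the scatter of the later stretch. The north-west run, counting E made, reads 0.0147 /M/min between 19 min and 31 min. Still, the pace has moved once, and no reading lies past 31 min. So we take 63.1% as the high side.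

The forecast says 60%, within 54% to 65%, lower than our figure, allowing for “a faster early phase, or slow activity loss, or an order above two”. Its low end needs a mean pace of 0.00793 /M/min from 31 min on.

The flask gives 56.2%, by these steps:

    Q ⇌ G, settled at all times (0.3650)
    G + L → E (0.1038 /M/min)
    2 L → Wy (0.01062 /M/min)
    2 Q ⇌ Q2, settled at all times (0.3240 /M)

Our pace puts E made in the west run at half of the Q charged by 47.1 min, but the west run gets there at 54.0 min, later than that. Reckoned still through the balance, which the step to Wy does not keep, the south-east pace from 31 min to 78 min is 0.00953 /M/min, above what the forecast's low end needs. In the north-west run, from 31 min to 54.0 min, the pace is 0.0107 /M/min.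

(The earlier runs and the new flask were computed for substances that don't exist, noise included.)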